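The readings stem from a simulated flask from invented constants; the scatter is artificial.

Early in the fed runs D shows little: at 6.00 h G reads 22.1% on Friday and 20.3% on Sunday, with 69 mM and 93 mM of D. At 15.0 h the readings are 39.3% and 34.2%, a gap of 5.1 percentage points. Between those times, control of G seems to pass from its making to its use.

| flask | Q | D | remark | time |
|---|---|---|---|---|
| Friday's | 0.80 M (fed, over 5.0 h) | 69 mM | run made earlier; the fed solution adds 0.25 times the starting volume |  |
| Sunday's | 0.80 M (fed, over 5.0 h) | 93 mM | run made earlier; the fed solution adds 0.25 times the starting volume |  |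
| epsilon | 0.80 M | 80 mM | everything together at the start, the whole solution of Q included, so that from the start the volume is larger by 0.25 times the starting volume | 30 h |
| gamma | 0.80 M (fed, over 5.0 h) | 140 mM | the fed solution adds 0.25 times the starting volume | 30 h |

- Friday's (time / h: G / %, J / %, Q / %): 0.833: 1.3, 0.2, 16.2; 2.50: 4.6, 0, 45.6; 4.00: 10.7, 2.8, 68.2; 6.00: 22.1, 4.4, 74.0; 10.0: 34.8, 13.8, 51.9; 12.0: 37.1, 19.0, 43.4; 15.0: 39.3, 27.9, 33.6
- Sunday's (time / h: G / %, J / %, Q / %): 2.00: 3.4, 1.0, 36.4; 4.00: 11.4, 2.0, 67.1; 6.00: 20.3, 4.9, 74.9; 8.00: 27.7, 10.5, 62.1; 10.0: 31.5, 17.4, 51.5; 12.0: 34.0, 22.8, 43.6; 15.0: 34.2, 32.8, 34.2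

(scatter of a reading: 0.5 percentage points)

- the winner by amount of G, in percent of the Q charged; "neither" if no more than 2 percentage points parts them (epsilon / gamma / neither)
- how much G is there at the end, in percent of the Q charged: epsilon
- how much G is there at the end, in percent of the Q charged: gamma

- charges are per starting volume, the dose included; the dosed solution carries all of it
- steps that have been proposed: D + G -> D + J; 2 D <-> E; Q -> G
- percentages count the whole charge, also what has not yet gone in

I put a number on that crossing, using the two runs from 10.0 h to 15.0 h, after the feed. The fall of [Q] gives a making constant of 0.0844 h⁻¹. The rise of J over mean [G], pooled, gives a use constant of 0.0844 h⁻¹. The mean D of those runs, 81.0 mM, lies close to epsilon's 80 mM. Their quotient, 1.00, is my hand-over ratio h, the use constant over the making constant. Making over use is then [Q]/(h[G]), and G peaks where that equals one.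

Two views part here. The first chemist says late G follows its use, which grows with D: the use constant reads 0.0761 h⁻¹ on Friday and 0.0938 h⁻¹ on Sunday. Her forecast puts epsilon ahead, with 18.7% of G there against 11.5% in gamma; for gamma, “The dimer correction gives k′ ≈ 0.14 /h”.

The second chemist trusts the early readings. For him the use constant does not move with D, and gamma just runs 2.50 h late. With h equal to one in both flasks, G is x e^(−x), where x is the making constant times the time. That gives epsilon 20.1% and gamma 22.8%, so gamma wins. My epsilon number is his, slightly above the forecast's. For gamma I side with her: Sunday's use constant already exceeds the making constant, and gamma has more D than Sunday.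

The simulation puts epsilon ahead, with 19.8% of G there against 13.4% in gamma.

    D + G → D + J (k = 1.90 M⁻¹ h⁻¹)
    2 D ⇌ E (K = 5.40 M⁻¹, k = 0.540 M⁻¹ h⁻¹)
    Q → G (k = 0.0880 h⁻¹)

In epsilon, G is made faster than it is used at 7.09 h, by 1.59, and that early stretch is the second view's region. At 30 h in epsilon making is slower than use, at 0.384; h with the amounts then standing gives 0.361. Now read epsilon at 2.0 d: holding that ratio, my reckoning takes G from 19.8% to 7.50%. The computed flask holds 6.89%.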